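Numbering follows longipinane: C1 ketone carbon, C4/C5/C10/C11 cyclobutane, C6 CMe2, C7–C9 the ester-bearing carbons. Everything rests on cutting the seven-membered ring at C5–C6 and C7–C8, which excises a Me2C–CH(O) unit. Both bonds form in one pot from a cyclohexenyl 2-methylprop-1-enyl ether bearing an enol silane side chain: a Claisen rearrangement shifts the Me2C–CH=O unit from the C1 oxygen to C5, cis to the C4 side chain, and the unmasked aldehyde (C7) is trapped by the enol silane (C8) in a Mukaiyama aldol. The step exploits the γ,δ-unsaturated aldehyde pattern C7–C6–C5–C11=C1 and the 1,3-dioxygenation C7/C9. The cyclobutane bond C10–C11 is closed later, and the three esters are installed last, one hydroxyl at a time.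

Key step: step 8

Remark: in the Why lines every carbon of an intermediate carries the longipinane number of the target carbon it becomes; the side-chain methine (future C10) is carried as both epimers from step 5 to step 10 and converges in step 11, where it becomes a planar enolate carbon.
Remark: the (S)-configured amine catalyst of step 1 is assumed, by analogy with related enamine Michael additions, to give the (R)-enone; its antipode would be used otherwise.
Remark: the longipinane names of 19 to 26 denote the tricyclic skeleton with the configuration of the target, in which O7 is trans to O8 and O8 is cis to O9; the SMILES in the compound list are definitive.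

Step 1
Reactants: 1 propanal; 2 but-3-en-2-one
Product: 4 (4R)-4-methylcyclohex-2-en-1-one, via keto aldehyde 3 (not isolated)
Conditions: (S)-2-[methoxy(diphenyl)methyl]pyrrolidine (5 mol%), ethyl 3,4-dihydroxybenzoate (20 mol%), neat, 4 °C; then LiOH, i-PrOH, rt
Reagents that add atoms: none
Why: Enamine-catalysed asymmetric Michael addition of propanal to the enone followed by base-mediated aldol condensation (organocatalytic Robinson annulation) should work because the bulky pyrrolidine substituent shields one enamine face, which sets the methyl-bearing stereocentre (future C3).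

Step 2
Reactants: 4 (4R)-4-methylcyclohex-2-en-1-one
Product: 5 (4R,6R)-6-hydroxy-4-methylcyclohex-2-en-1-one
Conditions: LiN(i-Pr)2, THF, −78 °C; then 2-(benzenesulfonyl)-3-phenyloxaziridine, −78 °C
Reagents that add atoms: 2-(benzenesulfonyl)-3-phenyloxaziridine, O=S(=O)(c1ccccc1)N1OC1c1ccccc1
Why: Kinetic deprotonation gives the cross-conjugated α′-enolate, which the oxaziridine hydroxylates (Davis oxidation) by stereoelectronically preferred axial attack, placing the new oxygen (future C1 oxygen) trans to the pseudo-equatorial methyl group.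

Step 3
Reactants: 5 (4R,6R)-6-hydroxy-4-methylcyclohex-2-en-1-one; 6 3-bromo-2-methylprop-1-ene
Product: 7 (4R,6R)-4-methyl-6-(2-methylprop-2-enyloxy)cyclohex-2-en-1-one
Conditions: Ag2O, Et2O, rt, dark
Reagents that add atoms: none
Why: Silver-oxide-promoted Williamson etherification alkylates the α-hydroxy ketone without a free alkoxide, so the carbinol centre is not epimerised and the later vinyl ether is installed as its 2-methylallyl isomer.

Step 4
Reactants: 7 (4R,6R)-4-methyl-6-(2-methylprop-2-enyloxy)cyclohex-2-en-1-one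
Product: 8 (1S,4R,6R)-4-methyl-6-(2-methylprop-2-enyloxy)cyclohex-2-en-1-ol
Conditions: i-Bu2AlH, toluene, −78 °C
Reagents that add atoms: none
Why: 1,2-Reduction of the enone by the bulky aluminium hydride from the face anti to the neighbouring alkoxy group (polar Felkin–Anh control) should give the cis-1,2-diol monoether, which sets the carbinol centre that steers step 5.

Step 5
Reactants: 8 (1S,4R,6R)-4-methyl-6-(2-methylprop-2-enyloxy)cyclohex-2-en-1-ol; 9 ethyl 2-methyl-3-oxobutanoate
Product: 12 3-[(1S,4R,6R)-6-methyl-4-(2-methylprop-2-enyloxy)cyclohex-2-en-1-yl]butan-2-one (both side-chain epimers), via allyl keto ester 10 (not isolated), via keto acid 11 (not isolated)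
Conditions: 4-(dimethylamino)pyridine (cat.), 1,2-dichlorobenzene, 140 °C (EtOH distilled off); then 180 °C
Reagents that add atoms: none
Why: Transesterification to the allyl β-keto ester followed by thermal Carroll rearrangement ([3,3]-shift of its enol, then decarboxylation) forms C4–C10 suprafacially, so the ketone side chain enters cis to the ether oxygen and trans to the ring methyl while the alkene moves to C5=C11.

Step 6
Reactants: 12 3-[(1S,4R,6R)-6-methyl-4-(2-methylprop-2-enyloxy)cyclohex-2-en-1-yl]butan-2-one
Product: 13 3-[(1S,4R,6R)-6-methyl-4-(2-methylprop-1-enyloxy)cyclohex-2-en-1-yl]butan-2-one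
Conditions: RuHCl(CO)(PPh3)3 (2 mol%), toluene, 80 °C
Reagents that add atoms: none
Why: Ruthenium-hydride-catalysed allyl-to-vinyl ether isomerisation moves the terminal 1,1-disubstituted alkene into conjugation with oxygen, while the hindered internal ring alkene should be left alone and no stereocentre is touched.

Step 7
Reactants: 13 3-[(1S,4R,6R)-6-methyl-4-(2-methylprop-1-enyloxy)cyclohex-2-en-1-yl]butan-2-one
Product: 14 tert-butyldimethyl[3-[(1S,4R,6R)-6-methyl-4-(2-methylprop-1-enyloxy)cyclohex-2-en-1-yl]but-1-en-2-yloxy]silane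
Conditions: LiN(i-Pr)2, THF, −78 °C; then t-BuMe2SiOTf
Reagents that add atoms: tert-butyldimethylsilyl trifluoromethanesulfonate, CC(C)(C)[Si](C)(C)OS(=O)(=O)C(F)(F)F
Why: Kinetic deprotonation of the methyl ketone at the methyl group and O-silylation (regioselective enolate trapping) give the less substituted enol silane, which carries the future C8 as its nucleophilic terminus.

Step 8
Reactants: 14 tert-butyldimethyl[3-[(1S,4R,6R)-6-methyl-4-(2-methylprop-1-enyloxy)cyclohex-2-en-1-yl]but-1-en-2-yloxy]silane
Product: 16 (4R,4aS,8R,9aR)-8-(tert-butyldimethylsilyloxy)-4,5,9,9-tetramethyl-3,4,4a,5,7,8,9,9a-octahydro-6H-benzo[7]annulen-6-one (both C5 epimers), via Claisen aldehyde 15 (not isolated)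
Conditions: mesitylene, 2,6-di-tert-butyl-4-methylpyridine (5 mol%), 185 °C, sealed tube; then cool, CH2Cl2, t-BuMe2SiOTf (10 mol%), −78 °C
Reagents that add atoms: none
Why: On heating, the allyl 2-methylprop-1-enyl ether undergoes a concerted [3,3]-sigmatropic Claisen rearrangement that breaks the C1–O bond, forms C5–C6 and moves the alkene to C1=C11; the freed neopentyl aldehyde 15 is then O-silylated by the catalytic silyl triflate and attacked by the terminal carbon of the enol silane, forming C7–C8 with silyl transfer to the new oxygen (Mukaiyama aldol). The closest known reaction type is the aliphatic Claisen rearrangement of cyclohexenyl vinyl ethers that builds a quaternary α-carbon, run in tandem with a silyl-triflate-catalysed intramolecular Mukaiyama aldol. Only the aldol closes a ring: the seven-membered ring forms in a 7-(enolendo)-exo-trig closure onto the aldehyde carbon. C5 is set by the suprafacial shift, so the C1 oxygen stereocentre dictates that C6 arrives cis to the C4 side chain (cis ring fusion), and C7 is set in the open aldol transition state, where the bulky silyloxonium group should point to the convex face, away from the cyclohexene ring. The step needs the enol silane rather than the ring alkene to act as the nucleophile, which its far higher nucleophilicity secures, and it needs the enol silane to survive the thermal stage, which the hindered pyridine buffer and the absence of protic acid secure.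

Step 9
Reactants: 16 (4R,4aS,8R,9aR)-8-(tert-butyldimethylsilyloxy)-4,5,9,9-tetramethyl-3,4,4a,5,7,8,9,9a-octahydro-6H-benzo[7]annulen-6-one
Product: 17 (4R,4aS,8R,9aR)-6,8-bis(tert-butyldimethylsilyloxy)-4,5,9,9-tetramethyl-4,4a,5,8,9,9a-hexahydro-3H-benzo[7]annulene (both C5 epimers)
Conditions: LiN(i-Pr)2, THF, −78 °C; then t-BuMe2SiOTf
Reagents that add atoms: tert-butyldimethylsilyl trifluoromethanesulfonate, CC(C)(C)[Si](C)(C)OS(=O)(=O)C(F)(F)F
Why: Kinetic deprotonation takes the C8 methylene rather than the hindered tertiary C10–H, and O-silylation at low temperature (regioselective silyl enol ether formation) outruns β-elimination of the C7 silyloxy group.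

Step 10
Reactants: 17 (4R,4aS,8R,9aR)-6,8-bis(tert-butyldimethylsilyloxy)-4,5,9,9-tetramethyl-4,4a,5,8,9,9a-hexahydro-3H-benzo[7]annulene
Product: 18 7,8-bis(tert-butyldimethylsilyloxy)-1,2-epoxy-4,5,9,9-tetramethyldecahydro-6H-benzo[7]annulen-6-one (epoxide anti to the C9 and C5 substituents at the ring fusion; 7-O trans to 8-O; both C5 epimers)
Conditions: mCPBA (2.2 equiv), NaHCO3, CH2Cl2, 0 °C
Reagents that add atoms: 3-chloroperoxybenzoic acid, O=C(OO)c1cccc(Cl)c1
Why: Rubottom oxidation of the enol silane (attack anti to the neighbouring C7 silyloxy group, then 1,4-silyl shift) installs the C8 oxygen trans to the C7 oxygen, and the second equivalent epoxidises the ring alkene (Prilezhaev reaction) on the face anti to the quaternary C6 substituent.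

Step 11
Reactants: 18 7,8-bis(tert-butyldimethylsilyloxy)-1,2-epoxy-4,5,9,9-tetramethyldecahydro-6H-benzo[7]annulen-6-one
Product: 20 7,8-bis(tert-butyldimethylsilyloxy)longipinane-1,9-diol (7-O trans to 8-O; 8-O cis to 9-O), via tricyclic hydroxy ketone 19 (not isolated)
Conditions: KN(SiMe3)2, THF, −78 to 0 °C; then LiAlH4, 0 °C
Reagents that add atoms: none
Why: The α-silyloxy ketone should be deprotonated at C10 rather than at the shielded C8–H next to oxygen, and the enolate opens the epoxide at the proximal carbon C11 with inversion in a 4-exo-tet closure (intramolecular enolate alkylation by an epoxide, favoured over 5-endo attack at C1 by the collinearity requirement known from epoxynitrile cyclisations) in which the ring system allows only one configuration at the new quaternary C10, after which hydride reduces the C9 ketone from the face anti to the C8 silyloxy group to give the 8,9-cis relationship.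

Step 12
Reactants: 20 7,8-bis(tert-butyldimethylsilyloxy)longipinane-1,9-diol
Product: 21 7,8-bis(tert-butyldimethylsilyloxy)-9-hydroxylongipinan-1-one
Conditions: Dess–Martin periodinane (1.1 equiv), NaHCO3, CH2Cl2, 0 °C
Reagents that add atoms: none
Why: Dess–Martin oxidation is expected to take the accessible C1 carbinol and to leave the C9 carbinol, which is flanked by the quaternary C10 and the silyloxy-bearing C8 (chemoselective alcohol oxidation).

Step 13
Reactants: 21 7,8-bis(tert-butyldimethylsilyloxy)-9-hydroxylongipinan-1-one; 22 (2Z)-2-methylbut-2-enoic acid (angelic acid)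
Product: 23 7,8-bis(tert-butyldimethylsilyloxy)-9-[(2Z)-2-methylbut-2-enoyloxy]longipinan-1-one
Conditions: 22, 2,4,6-trichlorobenzoyl chloride, Et3N, toluene, rt; then 21, 80 °C
Reagents that add atoms: none
Why: Yamaguchi esterification through the mixed 2,4,6-trichlorobenzoic anhydride, run without a nucleophilic catalyst to suppress angelate-to-tiglate isomerisation, should acylate the C9 hydroxyl, the only free one, with the (Z)-geometry intact, at a stage where no other ester is present that could migrate under the forcing conditions.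

Step 14
Reactants: 23 7,8-bis(tert-butyldimethylsilyloxy)-9-[(2Z)-2-methylbut-2-enoyloxy]longipinan-1-one
Product: 24 7,8-dihydroxy-9-[(2Z)-2-methylbut-2-enoyloxy]longipinan-1-one
Conditions: HF·pyridine, pyridine, THF, 0 °C to rt
Reagents that add atoms: none
Why: Fluoride-mediated cleavage of both silyl ethers (desilylation) under buffered, non-basic conditions frees the 7,8-diol without touching the ketone, the angelate or any stereocentre, and acyl migration from O9 to O8 should be slow in the absence of base.

Step 15
Reactants: 24 7,8-dihydroxy-9-[(2Z)-2-methylbut-2-enoyloxy]longipinan-1-one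
Product: 25 8-acetoxy-7-hydroxy-9-[(2Z)-2-methylbut-2-enoyloxy]longipinan-1-one
Conditions: Ac2O (1.1 equiv), pyridine, CH2Cl2, 0 °C
Reagents that add atoms: acetic anhydride, CC(=O)OC(C)=O
Why: Acetylation with a slight excess of anhydride at low temperature (site-selective acylation) should select the C8 hydroxyl, because the C7 hydroxyl is neopentyl and shielded by the adjacent C6 gem-dimethyl group.

Step 16
Reactants: 25 8-acetoxy-7-hydroxy-9-[(2Z)-2-methylbut-2-enoyloxy]longipinan-1-one; 22 (2Z)-2-methylbut-2-enoic acid (angelic acid)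
Product: 26 8-acetoxy-7,9-bis[(2Z)-2-methylbut-2-enoyloxy]longipinan-1-one (CNP0197834.1)
Conditions: 22, 2,4,6-trichlorobenzoyl chloride, Et3N, toluene, rt; then 25, 80 °C
Reagents that add atoms: none
Why: A second Yamaguchi-type esterification without a nucleophilic catalyst should acylate the remaining neopentyl C7 hydroxyl with the (Z)-geometry intact and complete the triester without touching any stereocentre.

Compound list
1 | propanal | CCC=O | starting material
2 | but-3-en-2-one | CC(=O)C=C | starting material
3 | (2R)-2-methyl-5-oxohexanal | O=C[C@H](C)CCC(C)=O | intermediate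
4 | (4R)-4-methylcyclohex-2-en-1-one | C[C@H]1C=CC(=O)CC1 | intermediate
5 | (4R,6R)-6-hydroxy-4-methylcyclohex-2-en-1-one | C[C@H]1C=CC(=O)[C@H](O)C1 | intermediate
6 | 3-bromo-2-methylprop-1-ene | C=C(C)CBr | starting material
7 | (4R,6R)-4-methyl-6-(2-methylprop-2-enyloxy)cyclohex-2-en-1-one | C[C@H]1C=CC(=O)[C@H](OCC(C)=C)C1 | intermediate
8 | (1S,4R,6R)-4-methyl-6-(2-methylprop-2-enyloxy)cyclohex-2-en-1-ol | C[C@H]1C=C[C@H](O)[C@H](OCC(C)=C)C1 | intermediate
9 | ethyl 2-methyl-3-oxobutanoate | CCOC(=O)C(C)C(C)=O | starting material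
10 | (1S,4R,6R)-4-methyl-6-(2-methylprop-2-enyloxy)cyclohex-2-en-1-yl 2-methyl-3-oxobutanoate | C[C@H]1C=C[C@H](OC(=O)C(C)C(C)=O)[C@H](OCC(C)=C)C1 | intermediate
11 | 2-methyl-2-[(1S,4R,6R)-6-methyl-4-(2-methylprop-2-enyloxy)cyclohex-2-en-1-yl]-3-oxobutanoic acid (both epimers at the quaternary carbon) | C[C@@H]1C[C@@H](OCC(C)=C)C=C[C@H]1C(C)(C(O)=O)C(C)=O | intermediate
12 | 3-[(1S,4R,6R)-6-methyl-4-(2-methylprop-2-enyloxy)cyclohex-2-en-1-yl]butan-2-one (both side-chain epimers) | C[C@@H]1C[C@@H](OCC(C)=C)C=C[C@H]1C(C)C(C)=O | intermediate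
13 | 3-[(1S,4R,6R)-6-methyl-4-(2-methylprop-1-enyloxy)cyclohex-2-en-1-yl]butan-2-one (both side-chain epimers) | C[C@@H]1C[C@@H](OC=C(C)C)C=C[C@H]1C(C)C(C)=O | intermediate
14 | tert-butyldimethyl[3-[(1S,4R,6R)-6-methyl-4-(2-methylprop-1-enyloxy)cyclohex-2-en-1-yl]but-1-en-2-yloxy]silane (both side-chain epimers) | C[C@@H]1C[C@@H](OC=C(C)C)C=C[C@H]1C(C)C(=C)O[Si](C)(C)C(C)(C)C | intermediate
15 | 2-[(1R,5R,6S)-6-[3-(tert-butyldimethylsilyloxy)but-3-en-2-yl]-5-methylcyclohex-2-en-1-yl]-2-methylpropanal (both side-chain epimers) | C[C@@H]1CC=C[C@@H](C(C)(C)C=O)[C@H]1C(C)C(=C)O[Si](C)(C)C(C)(C)C | intermediate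
16 | (4R,4aS,8R,9aR)-8-(tert-butyldimethylsilyloxy)-4,5,9,9-tetramethyl-3,4,4a,5,7,8,9,9a-octahydro-6H-benzo[7]annulen-6-one (both C5 epimers) | C[C@@H]1CC=C[C@@H]2[C@H]1C(C)C(=O)C[C@@H](O[Si](C)(C)C(C)(C)C)C2(C)C | intermediate
17 | (4R,4aS,8R,9aR)-6,8-bis(tert-butyldimethylsilyloxy)-4,5,9,9-tetramethyl-4,4a,5,8,9,9a-hexahydro-3H-benzo[7]annulene (both C5 epimers) | C[C@@H]1CC=C[C@@H]2[C@H]1C(C)C(O[Si](C)(C)C(C)(C)C)=C[C@@H](O[Si](C)(C)C(C)(C)C)C2(C)C | intermediate
18 | 7,8-bis(tert-butyldimethylsilyloxy)-1,2-epoxy-4,5,9,9-tetramethyldecahydro-6H-benzo[7]annulen-6-one (epoxide anti to the ring-fusion substituents; 7-O trans to 8-O; both C5 epimers) | C[C@@H]1C[C@@H]3O[C@@H]3[C@@H]2[C@H]1C(C)C(=O)[C@H](O[Si](C)(C)C(C)(C)C)[C@@H](O[Si](C)(C)C(C)(C)C)C2(C)C | intermediate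
19 | 7,8-bis(tert-butyldimethylsilyloxy)-1-hydroxylongipinan-9-one | CC(C)(C)[Si](C)(C)O[C@@H]1[C@@H](O[Si](C)(C)C(C)(C)C)C(=O)[C@]2(C)[C@@H]3[C@@H]([C@H]2[C@@H](O)C[C@H]3C)C1(C)C | intermediate
20 | 7,8-bis(tert-butyldimethylsilyloxy)longipinane-1,9-diol | CC(C)(C)[Si](C)(C)O[C@@H]1[C@@H](O[Si](C)(C)C(C)(C)C)[C@@H](O)[C@]2(C)[C@@H]3[C@@H]([C@H]2[C@@H](O)C[C@H]3C)C1(C)C | intermediate
21 | 7,8-bis(tert-butyldimethylsilyloxy)-9-hydroxylongipinan-1-one | CC(C)(C)[Si](C)(C)O[C@@H]1[C@@H](O[Si](C)(C)C(C)(C)C)[C@@H](O)[C@]2(C)[C@@H]3[C@@H]([C@H]2C(=O)C[C@H]3C)C1(C)C | intermediate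
22 | (2Z)-2-methylbut-2-enoic acid (angelic acid) | C/C=C(/C)C(=O)O | starting material
23 | 7,8-bis(tert-butyldimethylsilyloxy)-9-[(2Z)-2-methylbut-2-enoyloxy]longipinan-1-one | CC(C)(C)[Si](C)(C)O[C@@H]1[C@@H](O[Si](C)(C)C(C)(C)C)[C@@H](OC(=O)/C(C)=C\C)[C@]2(C)[C@@H]3[C@@H]([C@H]2C(=O)C[C@H]3C)C1(C)C | intermediate
24 | 7,8-dihydroxy-9-[(2Z)-2-methylbut-2-enoyloxy]longipinan-1-one | O[C@@H]1[C@@H](O)[C@@H](OC(=O)/C(C)=C\C)[C@]2(C)[C@@H]3[C@@H]([C@H]2C(=O)C[C@H]3C)C1(C)C | intermediate
25 | 8-acetoxy-7-hydroxy-9-[(2Z)-2-methylbut-2-enoyloxy]longipinan-1-one | O[C@@H]1[C@@H](OC(C)=O)[C@@H](OC(=O)/C(C)=C\C)[C@]2(C)[C@@H]3[C@@H]([C@H]2C(=O)C[C@H]3C)C1(C)C | intermediate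
26 | 8-acetoxy-7,9-bis[(2Z)-2-methylbut-2-enoyloxy]longipinan-1-one (CNP0197834.1) | C/C=C(/C)C(=O)O[C@@H]1[C@@H](OC(C)=O)[C@@H](OC(=O)/C(C)=C\C)[C@]2(C)[C@@H]3[C@@H]([C@H]2C(=O)C[C@H]3C)C1(C)C | target

Total step count: 16. Longest linear sequence: 16 steps (fully linear from propanal and but-3-en-2-one).

Steps most likely to fail

Step 8. The thermal stage may erode the enol silane, and the Lewis-acid stage may close the seven-membered ring with poor facial control at C7. The fallback separates the two bond formations and closes the ring as a reversible enolate aldol. It sets out from 13: heating alone (mesitylene, 185 °C) should give the keto aldehyde 3-[(1S,2R,6R)-6-methyl-2-(2-methyl-1-oxopropan-2-yl)cyclohex-3-en-1-yl]butan-2-one F1. LiN(SiMe3)2 (THF, −78 to 0 °C) then forms the kinetic methyl-ketone enolate, which adds to the non-enolisable aldehyde; because this intramolecular aldol is reversible, the carbinol centre can settle under thermodynamic control, giving (4R,4aS,8R,9aR)-8-hydroxy-4,5,9,9-tetramethyl-3,4,4a,5,7,8,9,9a-octahydro-6H-benzo[7]annulen-6-one F2. Silylation (t-BuMe2SiOTf, 2,6-lutidine) comes back to the route at 16.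

Step 11. The four-membered ring closure may lose to enolate O-alkylation, or to deprotonation on the C8 side with expulsion of silanolate. The fallback replaces the anionic closure by a cationic one. It sets out from 18: the C10-side enolate is trapped as it forms (LiN(i-Pr)2, Me3SiCl present from the start, THF, −78 °C) as the C9–C10 trimethylsilyl enol ether of 18 F3. BF3·OEt2 (CH2Cl2, −78 °C) then activates the epoxide for a Mukaiyama-type alkylation by the enol silane, so that no free enolate is present. Aqueous work-up comes back to the route at 19, which is reduced with LiAlH4 to 20 as in the second stage of step 11.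

Step 13. Acylation of the C9 hydroxyl, which lies between the quaternary C10 and the silyloxy-bearing C8, may stall, and forcing it risks angelate-to-tiglate isomerisation. The fallback builds the angelate double bond after acylation. It sets out from 21: the hydroxyl is acylated with 2-[bis(2,2,2-trifluoroethoxy)phosphoryl]propanoyl chloride, an acylating agent that has no double bond to isomerise and therefore tolerates a nucleophilic catalyst and heat (4-(dimethylamino)pyridine, pyridine, CH2Cl2, 40 °C), to give 7,8-bis(tert-butyldimethylsilyloxy)-9-{2-[bis(2,2,2-trifluoroethoxy)phosphoryl]propanoyloxy}longipinan-1-one F4. A Z-selective Still–Gennari olefination with acetaldehyde (KN(SiMe3)2, 18-crown-6, THF, −78 °C) then forms the (Z)-2-methylbut-2-enoate in place and comes back to the route at 23.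

Further compounds
F1 | step 8 | 3-[(1S,2R,6R)-6-methyl-2-(2-methyl-1-oxopropan-2-yl)cyclohex-3-en-1-yl]butan-2-one (both side-chain epimers) | C[C@@H]1CC=C[C@@H](C(C)(C)C=O)[C@H]1C(C)C(C)=O
F2 | step 8 | (4R,4aS,8R,9aR)-8-hydroxy-4,5,9,9-tetramethyl-3,4,4a,5,7,8,9,9a-octahydro-6H-benzo[7]annulen-6-one (both C5 epimers) | C[C@@H]1CC=C[C@@H]2[C@H]1C(C)C(=O)C[C@@H](O)C2(C)C
F3 | step 11 | C9–C10 trimethylsilyl enol ether of 18 | C[C@@H]1C[C@@H]3O[C@@H]3[C@@H]2[C@H]1C(C)=C(O[Si](C)(C)C)[C@H](O[Si](C)(C)C(C)(C)C)[C@@H](O[Si](C)(C)C(C)(C)C)C2(C)C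
F4 | step 13 | 7,8-bis(tert-butyldimethylsilyloxy)-9-{2-[bis(2,2,2-trifluoroethoxy)phosphoryl]propanoyloxy}longipinan-1-one (both epimers at the phosphonate-bearing carbon) | CC(C)(C)[Si](C)(C)O[C@@H]1[C@@H](O[Si](C)(C)C(C)(C)C)[C@@H](OC(=O)C(C)P(=O)(OCC(F)(F)F)OCC(F)(F)F)[C@]2(C)[C@@H]3[C@@H]([C@H]2C(=O)C[C@H]3C)C1(C)C
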